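# Proposed total synthesis of CNP0142137.1

The oxolane bridging the ten-membered ring (O, quaternary C4, C3, C2 and C1–H in germacrane numbering) sits next to the tertiary carbinol C10: this anti ether/alcohol pair is read as a latent trans-epoxide and C4 as a latent methyl ketone. In the key step an epoxy-alkyl Grignard reagent (C1–C3, C8–C10, a furan as masked butenolide) adds to an auxiliary-bearing pyruvaldehyde acetal and the tertiary alkoxide opens the epoxide 5-exo, so that C3–C4 and O–C1 form in one operation and C4, C1 and C10 are set. A vinylogous Mukaiyama reaction between C5 and C6 then closes the carbocycle, and elimination gives the enol lactone.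

Key step: step 9

Locants (germacrane numbering): C1 = oxolane CH, C4 = oxolane C(CH3), C5 = vinylic CH, C6 = enol-lactone carbon, C7/C11 = butenolide β/α carbons, C8 = acyloxy CH, C10 = carbinol carbon, C12 = lactone C=O, C13 = CH2OAc. TBS = tert-butyl(dimethyl)silyl, TMS = trimethylsilyl.

Assumption: the sense of induction of (S)-TRIP (step 3) and of the (4R,5R)-dioxolane auxiliary (step 9) is assigned by analogy with simple substrates; each controller has an available antipode, which would be used if the sense proved opposite. Both enantiomers of the bis-hydroxamic acid ligand (step 6) are available, and the one that gives the configuration drawn is used.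

## Route

Step 1
Reactants: 1 furan-3,4-diyldimethanol
Product: 2 [4-(TBSO-methyl)furan-3-yl]methanol
Conditions: NaH (1.0 equiv), THF, 0 °C; TBSCl (1.0 equiv), 0 → 23 °C
Reagents that add atoms: tert-butyl(chloro)dimethylsilane CC(C)(C)[Si](C)(C)Cl
Why: One equivalent of NaH gives the sparingly soluble monosodium alkoxide, which should be silylated once (monosilylation of a symmetric diol); no stereocentre is formed.

Step 2
Reactants: 2 [4-(TBSO-methyl)furan-3-yl]methanol
Product: 3 4-(TBSO-methyl)furan-3-carbaldehyde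
Conditions: activated MnO2 (excess), CH2Cl2, 23 °C
Reagents that add atoms: none
Why: MnO2 oxidation of a furylic (benzylic-type) primary alcohol should stop at the aldehyde and leave the silyl ether and the furan untouched.

Step 3
Reactants: 3 4-(TBSO-methyl)furan-3-carbaldehyde
Product: 5 (1S)-1-[4-(TBSO-methyl)furan-3-yl]but-3-yn-1-ol, via borate ester 4 (not isolated)
Conditions: allenylboronic acid pinacol ester (1.5 equiv), (S)-TRIP (5 mol%), 4 Å molecular sieves, toluene, 0 °C; aqueous work-up
Reagents that add atoms: allenylboronic acid pinacol ester C=C=CB1OC(C)(C)C(C)(C)O1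
Why: Chiral-phosphoric-acid-catalysed propargylboration through a closed six-membered SE2′ transition state, in which the catalyst should shield the Re face so that Si-face attack sets the (S)-carbinol C8.

Step 4
Reactants: 5 (1S)-1-[4-(TBSO-methyl)furan-3-yl]but-3-yn-1-ol
Product: 6 (1S)-1-(TBSO)-1-[4-(TBSO-methyl)furan-3-yl]but-3-yne (bis-TBS ether)
Conditions: TBSCl, imidazole, DMF, 23 °C
Reagents that add atoms: tert-butyl(chloro)dimethylsilane CC(C)(C)[Si](C)(C)Cl
Why: Standard O-silylation of a secondary alcohol, needed so that C8–O cannot direct metalation or epoxidation later; C8 is untouched.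

Step 5
Reactants: 6 bis-TBS alkyne
Product: 9 (3E,6S)-6-(TBSO)-6-[4-(TBSO-methyl)furan-3-yl]-4-methylhex-3-en-1-ol, via alkenylalane 7 (not isolated), via lithium aluminate 8 (not isolated)
Conditions: Me3Al (3 equiv), Cp2ZrCl2 (0.3 equiv), CH2Cl2, 0 → 23 °C; n-BuLi, THF, −78 °C; ethylene oxide, −78 → 23 °C
Reagents that add atoms: trimethylaluminium C[Al](C)C; ethylene oxide C1CO1
Why: Negishi carboalumination adds CH3 and Al syn with Al at the terminal carbon, and the alkenylaluminate should open ethylene oxide with retention, which fixes the (E)-trisubstituted C1=C10 alkene and brings in C2 and C3.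

Step 6
Reactants: 9 (3E,6S)-homoallylic alcohol
Product: 10 2-[(2R,3R)-3-{(2S)-2-(TBSO)-2-[4-(TBSO-methyl)furan-3-yl]ethyl}-3-methyloxiran-2-yl]ethan-1-ol
Conditions: Hf(OtBu)4 (10 mol%), trans-N,N′-dihydroxy-N,N′-bis(2,2-diphenylacetyl)cyclohexane-1,2-diamine (11 mol%, whichever enantiomer leads to the (2R,3R)-epoxide), cumene hydroperoxide, DMPU, 4 Å molecular sieves, toluene, 0 °C
Reagents that add atoms: cumene hydroperoxide CC(C)(OO)c1ccccc1
Why: Hydroxyl-directed catalytic asymmetric epoxidation of a homoallylic alcohol, in which the metal-bound peroxide should reach only the alkene next to the free OH (furan spared), the ligand selects the face giving the (R,R)-epoxide, and the trans relationship follows from the E-alkene.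

Step 7
Reactants: 10 epoxy alcohol
Product: 11 (2R,3R)-3-(2-iodoethyl)-2-methyl-2-{(2S)-2-(TBSO)-2-[4-(TBSO-methyl)furan-3-yl]ethyl}oxirane
Conditions: I2, PPh3, imidazole, CH2Cl2, 0 °C, dark
Reagents that add atoms: iodine II
Why: Appel iodination of the primary alcohol under imidazole buffering, which should leave the epoxide, the silyl ethers and all stereocentres untouched.

Step 8
Reactants: 12 1,1-dimethoxypropan-2-one; 13 (2R,3R)-1,4-dimethoxybutane-2,3-diol
Product: 14 1-[(4R,5R)-4,5-bis(methoxymethyl)-1,3-dioxolan-2-yl]ethan-1-one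
Conditions: p-TsOH·H2O (cat.), benzene, reflux, methanol removed over 4 Å molecular sieves
Reagents that add atoms: none
Why: Acid-catalysed transacetalisation driven by removal of methanol; the C2-symmetric diol makes the acetal carbon non-stereogenic and installs the chelating auxiliary.

Step 9
Reactants: 11 epoxy iodide; 14 chiral keto acetal
Product: 19 (2R,4S)-4-(TBSO)-4-[4-(TBSO-methyl)furan-3-yl]-2-{(2S,5R)-5-[(4R,5R)-4,5-bis(methoxymethyl)-1,3-dioxolan-2-yl]-5-methyloxolan-2-yl}butan-2-ol, via alkyllithium 15 (not isolated), via alkylmagnesium bromide 16 (not isolated), via bromomagnesium alkoxide 17 (not isolated), via potassium alkoxide 18 (not isolated)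
Conditions: t-BuLi (2.1 equiv), Et2O/pentane, −78 °C; MgBr2·OEt2, −78 °C; 14, THF, −78 °C; then KOtBu, THF, −78 → 40 °C; H2O
Reagents that add atoms: none
Why: Iodine–lithium exchange and transmetalation give a primary alkylmagnesium bromide that adds to the ketone of 14 (C3–C4), and after exchange of the counter-ion for potassium the tertiary alkoxide attacks the secondary epoxide carbon C1 from the rear (O–C1); the closest known types are Grignard addition to a chiral α-keto acetal and base-mediated epoxy-alcohol cyclisation. The oxolane closes in the 5-exo-tet mode. C4 should be controlled by the C2-symmetric dioxolane through a magnesium chelate linking the carbonyl oxygen, an acetal oxygen and a methoxymethyl arm; C1 is set by SN2 inversion of the (R)-epoxide carbon; C10 keeps the epoxide configuration and is released as the tertiary alcohol. The step needs attack at C1 (5-exo) and not at the tertiary C10 (6-endo), which the basic, Lewis-acid-poor potassium alkoxide should secure. It also needs the carbanion to survive beside the epoxide, which the low temperature and the fast addition to the activated keto acetal should secure.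

Step 10
Reactants: 19 oxolane carbinol
Product: 20 the primary alcohol of 19 (furan CH2OH free, C8–OTBS kept)
Conditions: HF·pyridine, pyridine, THF, 0 °C
Reagents that add atoms: none
Why: Selective desilylation, since buffered fluoride should cleave the unhindered primary silyl ether much faster than the secondary one and leave the dioxolane alone.

Step 11
Reactants: 20 furylmethanol
Product: 23 butenolide: 3-(hydroxymethyl)-4-[(1S,3R)-1-(TBSO)-3-hydroxy-3-{(2S,5R)-5-[(4R,5R)-4,5-bis(methoxymethyl)-1,3-dioxolan-2-yl]-5-methyloxolan-2-yl}butyl]furan-2(5H)-one, via trilithiated furan 21 (not isolated), via furylborate 22 (not isolated)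
Conditions: n-BuLi (3.3 equiv), THF, −78 → 0 °C; B(OMe)3, −78 → 0 °C; 30% H2O2, aqueous NaHCO3, 0 °C; Et3N
Reagents that add atoms: hydrogen peroxide OO
Why: Alkoxide-directed ortho-lithiation of the 3-furylmethanol should place lithium on the adjacent furan α-carbon (C12), and borylation–peroxide oxidation gives the 2-hydroxyfuran, which tautomerises to the conjugated 2(5H)-furanone.

Step 12
Reactants: 23 butenolide acetal
Product: 26 (1S,4R,5E,8S,10R)-8-(TBSO)-1,4-epoxy-10,13-dihydroxygermacra-5,7(11)-dien-6,12-olide, via silyloxyfuran 24 (not isolated), via alkoxy butenolide 25 (not isolated)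
Conditions: TMSOTf (3.5 equiv), Et3N (4.5 equiv), CH2Cl2, 0 °C; slow addition to TMSOTf (2 equiv), CH2Cl2 (0.002 M), −78 → −20 °C; DBU, 23 °C; citric acid, MeOH work-up
Reagents that add atoms: none
Why: Silylation gives the 2-silyloxyfuran, whose γ-carbon C6 should attack the oxocarbenium ion released from the dioxolane in an intramolecular vinylogous Mukaiyama aldol-type reaction (ten-membered carbocycle), and DBU then expels the auxiliary alkoxide by E1cB elimination to give the enol lactone in the only C5=C6 geometry the bridged ring allows (C4 cis to C7).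

Step 13
Reactants: 26 macrocyclic diol
Product: 27 (1S,4R,5E,8S,10R)-13-acetoxy-8-(TBSO)-1,4-epoxy-10-hydroxygermacra-5,7(11)-dien-6,12-olide
Conditions: Ac2O (1.2 equiv), pyridine, CH2Cl2, 0 °C
Reagents that add atoms: acetic anhydride CC(=O)OC(C)=O
Why: Acetylation under mild base should be selective for the primary allylic alcohol over the hindered tertiary C10 alcohol.

Step 14
Reactants: 27 acetate
Product: 28 (1S,4R,5E,8S,10R)-13-acetoxy-1,4-epoxy-8,10-dihydroxygermacra-5,7(11)-dien-6,12-olide
Conditions: HF·pyridine, THF, 0 → 23 °C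
Reagents that add atoms: none
Why: Fluoride desilylation under non-basic conditions should free the C8 alcohol without acetate loss or translactonisation to C8.

Step 15
Reactants: 29 methyl (2S)-2-methyloxirane-2-carboxylate
Product: 30 (2S)-2-methyloxirane-2-carboxylic acid
Conditions: LiOH·H2O, THF/H2O, 0 °C; cold dilute HCl to pH 3, extraction
Reagents that add atoms: lithium hydroxide [Li+].[OH-]
Why: Saponification of the methyl ester at low temperature followed by careful acidification should give the glycidic acid with the quaternary epoxide centre untouched.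

Step 16
Reactants: 28 C8 alcohol; 30 (2S)-2-methyloxirane-2-carboxylic acid
Product: 32 CNP0142137.1, via mixed anhydride 31 (not isolated)
Conditions: 30, 2,4,6-trichlorobenzoyl chloride, Et3N, THF, 0 °C; then 28, DMAP, toluene, 23 °C
Reagents that add atoms: none
Why: Yamaguchi esterification, in which DMAP should attack the aliphatic carbonyl of the mixed anhydride and the acylpyridinium acylates the secondary C8 alcohol and not the tertiary C10 alcohol; the side-chain epoxide centre is bought.

## Compound list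

1 | furan-3,4-diyldimethanol | OCc1cocc1CO | starting material
2 | [4-(TBSO-methyl)furan-3-yl]methanol | OCc1cocc1CO[Si](C)(C)C(C)(C)C | intermediate
3 | 4-(TBSO-methyl)furan-3-carbaldehyde | O=Cc1cocc1CO[Si](C)(C)C(C)(C)C | intermediate
4 | pinacol borate ester of 5 | C#CC[C@H](OB1OC(C)(C)C(C)(C)O1)c1cocc1CO[Si](C)(C)C(C)(C)C | intermediate (not isolated)
5 | (1S)-1-[4-(TBSO-methyl)furan-3-yl]but-3-yn-1-ol | C#CC[C@H](O)c1cocc1CO[Si](C)(C)C(C)(C)C | intermediate
6 | (1S)-1-(TBSO)-1-[4-(TBSO-methyl)furan-3-yl]but-3-yne | C#CC[C@H](O[Si](C)(C)C(C)(C)C)c1cocc1CO[Si](C)(C)C(C)(C)C | intermediate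
7 | (E)-alkenyl(dimethyl)alane from 6 | C[Al](C)/C=C(\C)C[C@H](O[Si](C)(C)C(C)(C)C)c1cocc1CO[Si](C)(C)C(C)(C)C | intermediate (not isolated)
8 | lithium butyl(alkenyl)dimethylaluminate | [Li+].CCCC[Al-](C)(C)/C=C(\C)C[C@H](O[Si](C)(C)C(C)(C)C)c1cocc1CO[Si](C)(C)C(C)(C)C | intermediate (not isolated)
9 | (3E,6S)-6-(TBSO)-6-[4-(TBSO-methyl)furan-3-yl]-4-methylhex-3-en-1-ol | OCC/C=C(\C)C[C@H](O[Si](C)(C)C(C)(C)C)c1cocc1CO[Si](C)(C)C(C)(C)C | intermediate
10 | 2-[(2R,3R)-3-{(2S)-2-(TBSO)-2-[4-(TBSO-methyl)furan-3-yl]ethyl}-3-methyloxiran-2-yl]ethan-1-ol | OCC[C@H]1O[C@]1(C)C[C@H](O[Si](C)(C)C(C)(C)C)c1cocc1CO[Si](C)(C)C(C)(C)C | intermediate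
11 | (2R,3R)-3-(2-iodoethyl)-2-methyl-2-{(2S)-2-(TBSO)-2-[4-(TBSO-methyl)furan-3-yl]ethyl}oxirane | ICC[C@H]1O[C@]1(C)C[C@H](O[Si](C)(C)C(C)(C)C)c1cocc1CO[Si](C)(C)C(C)(C)C | intermediate
12 | 1,1-dimethoxypropan-2-one | CC(=O)C(OC)OC | starting material
13 | (2R,3R)-1,4-dimethoxybutane-2,3-diol | COC[C@@H](O)[C@H](O)COC | starting material
14 | 1-[(4R,5R)-4,5-bis(methoxymethyl)-1,3-dioxolan-2-yl]ethan-1-one | CC(=O)C1O[C@H](COC)[C@@H](COC)O1 | intermediate
15 | primary alkyllithium from 11 | [Li]CC[C@H]1O[C@]1(C)C[C@H](O[Si](C)(C)C(C)(C)C)c1cocc1CO[Si](C)(C)C(C)(C)C | intermediate (not isolated)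
16 | alkylmagnesium bromide from 15 | Br[Mg]CC[C@H]1O[C@]1(C)C[C@H](O[Si](C)(C)C(C)(C)C)c1cocc1CO[Si](C)(C)C(C)(C)C | intermediate (not isolated)
17 | bromomagnesium tertiary alkoxide (C3–C4 adduct, epoxide intact, C4 R) | C[C@@](O[Mg]Br)(CC[C@H]1O[C@]1(C)C[C@H](O[Si](C)(C)C(C)(C)C)c1cocc1CO[Si](C)(C)C(C)(C)C)C1O[C@H](COC)[C@@H](COC)O1 | intermediate (not isolated)
18 | potassium alkoxide of the same adduct | C[C@@]([O-])(CC[C@H]1O[C@]1(C)C[C@H](O[Si](C)(C)C(C)(C)C)c1cocc1CO[Si](C)(C)C(C)(C)C)C1O[C@H](COC)[C@@H](COC)O1.[K+] | intermediate (not isolated)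
19 | (2R,4S)-4-(TBSO)-4-[4-(TBSO-methyl)furan-3-yl]-2-{(2S,5R)-5-[(4R,5R)-4,5-bis(methoxymethyl)-1,3-dioxolan-2-yl]-5-methyloxolan-2-yl}butan-2-ol | COC[C@H]2OC(O[C@@H]2COC)[C@@]1(C)CC[C@H](O1)[C@](C)(O)C[C@H](O[Si](C)(C)C(C)(C)C)c1cocc1CO[Si](C)(C)C(C)(C)C | intermediate
20 | primary alcohol of 19 (furan CH2OH free) | COC[C@H]2OC(O[C@@H]2COC)[C@@]1(C)CC[C@H](O1)[C@](C)(O)C[C@H](O[Si](C)(C)C(C)(C)C)c1cocc1CO | intermediate
21 | C12-lithiated furan, dilithium dialkoxide | COC[C@H]2OC(O[C@@H]2COC)[C@@]1(C)CC[C@H](O1)[C@](C)(O[Li])C[C@H](O[Si](C)(C)C(C)(C)C)c1coc([Li])c1CO[Li] | intermediate (not isolated)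
22 | lithium furyl(trimethoxy)borate | COC[C@H]2OC(O[C@@H]2COC)[C@@]1(C)CC[C@H](O1)[C@](C)(O[Li])C[C@H](O[Si](C)(C)C(C)(C)C)c1coc([B-](OC)(OC)OC)c1CO[Li].[Li+] | intermediate (not isolated)
23 | 3-(hydroxymethyl)-4-substituted furan-2(5H)-one (C8 S, C10 R, oxolane 2S,5R, dioxolane 4R,5R) | COC[C@H]2OC(O[C@@H]2COC)[C@@]1(C)CC[C@H](O1)[C@](C)(O)C[C@H](O[Si](C)(C)C(C)(C)C)C1=C(CO)C(=O)OC1 | intermediate
24 | 2-(trimethylsilyloxy)furan, C10 and C13 O-TMS | COC[C@H]2OC(O[C@@H]2COC)[C@@]1(C)CC[C@H](O1)[C@](C)(O[Si](C)(C)C)C[C@H](O[Si](C)(C)C(C)(C)C)c1coc(O[Si](C)(C)C)c1CO[Si](C)(C)C | intermediate (not isolated)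
25 | cyclised butenolide with C5–O-auxiliary and C6–H (C5, C6 mixed) | C[Si](C)(C)OCC1=C2C(C(O[C@H](COC)[C@@H](COC)O[Si](C)(C)C)[C@@]3(C)CC[C@H](O3)[C@](C)(O[Si](C)(C)C)C[C@@H]2O[Si](C)(C)C(C)(C)C)OC1=O | intermediate (not isolated)
26 | (1S,4R,5E,8S,10R)-8-(TBSO)-1,4-epoxy-10,13-dihydroxygermacra-5,7(11)-dien-6,12-olide | OCC1=C2/C(=C\[C@@]3(C)CC[C@H](O3)[C@](C)(O)C[C@@H]2O[Si](C)(C)C(C)(C)C)OC1=O | intermediate
27 | (1S,4R,5E,8S,10R)-13-acetoxy-8-(TBSO)-1,4-epoxy-10-hydroxygermacra-5,7(11)-dien-6,12-olide | CC(=O)OCC1=C2/C(=C\[C@@]3(C)CC[C@H](O3)[C@](C)(O)C[C@@H]2O[Si](C)(C)C(C)(C)C)OC1=O | intermediate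
28 | (1S,4R,5E,8S,10R)-13-acetoxy-1,4-epoxy-8,10-dihydroxygermacra-5,7(11)-dien-6,12-olide | CC(=O)OCC1=C2/C(=C\[C@@]3(C)CC[C@H](O3)[C@](C)(O)C[C@@H]2O)OC1=O | intermediate
29 | methyl (2S)-2-methyloxirane-2-carboxylate | COC(=O)[C@]1(C)CO1 | starting material
30 | (2S)-2-methyloxirane-2-carboxylic acid | OC(=O)[C@]1(C)CO1 | intermediate
31 | (2S)-2-methyloxirane-2-carboxylic 2,4,6-trichlorobenzoic anhydride | O=C(OC(=O)[C@]1(C)CO1)c1c(Cl)cc(Cl)cc1Cl | intermediate (not isolated)
32 | CNP0142137.1, (1S,4R,5E,8S,10R)-13-acetoxy-1,4-epoxy-10-hydroxy-8-{[(2S)-2-methyloxirane-2-carbonyl]oxy}germacra-5,7(11)-dien-6,12-olide | CC(=O)OCC1=C2/C(=C\[C@@]3(C)CC[C@H](O3)[C@](C)(O)C[C@@H]2OC(=O)[C@]2(C)CO2)OC1=O | target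

## Step count and risks

Total step count: 16. Longest linear sequence: 14 steps (1 to 32 through steps 1–7, 9–14 and 16).

Steps most likely to fail, riskiest first:

Step 9. The carbanion may open its own epoxide in a 1,3-ring closure before it meets the ketone, and facial selectivity at C4 may erode if the magnesium chelate is not maintained. The fallback is a samarium Barbier coupling: iodide 11 and keto acetal F4 (of the handedness that delivers the R centre at C4) are mixed and treated with SmI2/HMPA in THF, so that the organosamarium is captured by the ketone as it forms. The samarium alkoxide is then exchanged with KOtBu and warmed, and the oxolane closes as before. This fallback sets out from 11 and F4, gives F5, which is taken through steps 10–12 in place of 19, and comes back at 26.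

Step 12. Ionisation of the cyclic acetal beside the quaternary ether carbon may be slow, the allylic silyloxy groups may ionise in competition, or oligomerisation may win over the medium-ring closure. The fallback sets out from 23: the acetal is hydrolysed with aqueous trifluoroacetic acid to the aldehyde F1. The ring is then closed at high dilution by an amine-mediated vinylogous Knoevenagel condensation (pyrrolidine, AcOH, toluene): iminium activation of the aldehyde, attack by the butenolide dienol at C6, and loss of the amine. This gives the enol lactone directly and comes back at 26.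

Step 11. The furylborate may undergo protodeboronation, or the electron-rich furan may be over-oxidised during the peroxide step. The fallback sets out from 20: the same alkoxide-directed lithiation is quenched with TMSCl (mild acidic work-up) to give the 2-trimethylsilylfuran F2. Photo-oxygenation with singlet oxygen (O2, rose bengal, visible light, −78 °C) should give the γ-hydroxybutenolide F3 with the carbonyl at the silylated carbon. NaBH4 in MeOH at 0 °C then reduces the lactol carbon to CH2 and comes back at 23.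

Further compounds
F0 | step 9 | see F4 and F5 | none
F1 | step 12 | aldehyde from 23: (2R,5S)-2-methyl-5-{(2R,4S)-4-(TBSO)-2-hydroxy-4-[4-(hydroxymethyl)-5-oxo-2,5-dihydrofuran-3-yl]butan-2-yl}oxolane-2-carbaldehyde | O=C[C@@]1(C)CC[C@H](O1)[C@](C)(O)C[C@H](O[Si](C)(C)C(C)(C)C)C1=C(CO)C(=O)OC1
F2 | step 11 | 2-trimethylsilylfuran analogue of 20 (TMS on the furan carbon next to the CH2OH-bearing carbon) | COC[C@H]2OC(O[C@@H]2COC)[C@@]1(C)CC[C@H](O1)[C@](C)(O)C[C@H](O[Si](C)(C)C(C)(C)C)c1coc([Si](C)(C)C)c1CO
F3 | step 11 | γ-hydroxybutenolide (5-hydroxy analogue of 23, lactol carbon unassigned) | COC[C@H]2OC(O[C@@H]2COC)[C@@]1(C)CC[C@H](O1)[C@](C)(O)C[C@H](O[Si](C)(C)C(C)(C)C)C1=C(CO)C(=O)OC1O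
F4 | step 9 | 1-[trans-4,5-bis(methoxymethyl)-1,3-dioxolan-2-yl]ethan-1-one (one enantiomer, made from 12 and the corresponding diol by the method of step 8; auxiliary drawn without its configuration here and in F5) | CC(=O)C1OC(COC)C(COC)O1
F5 | step 9 | oxolane carbinol carrying the trans-dioxolane of F4 (C8 S, C10 R, oxolane 2S,5R) | COCC2OC(OC2COC)[C@@]1(C)CC[C@H](O1)[C@](C)(O)C[C@H](O[Si](C)(C)C(C)(C)C)c1cocc1CO[Si](C)(C)C(C)(C)C
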